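## Structural features

The target is a linear trimer of (−)-epicatechin 3-O-gallate: three 2-arylchroman units, each with a 3,4-dihydroxyphenyl ring B at C2 and a galloyl ester on O3, joined by two aryl–C(sp3) bonds, C4 of the upper unit (U) to C6 of the middle unit (M) and C4 of M to C8 of the lower unit (L). It has eight stereocentres: C2 and C3 are 2R,3R (cis) in every unit, and C4 of U and C4 of M are both 4β (trans to O3), so that C2, C3 and C4 are contiguous in U and in M. The fragile parts are the two doubly benzylic interflavan bonds (they ionise in acid), the three gallate esters (base, organometallics) and the free polyphenol (air oxidation, C2 epimerisation in base), so the phenols stay benzylated until a final neutral hydrogenolysis and the esters are put on late. The real difficulty is twofold: the 4→6 bond is the disfavoured regiochemistry, because C8 of a flavan is the better nucleophile, and ring C of M is fully substituted, lies between two large aryl groups and has a diarylmethine stereocentre at C4. The key step uses the fact that C4, C4a, C8a and O1 of M, together with the two-carbon unit C3–C2, are the atoms of a 4-aryl-3,4-dihydrocoumarin, and that ring A of M is a phloroglucinol: once O5 and O7 are benzylated and U sits between them, the remaining hydroxyl (future O1) has two equivalent ortho carbons (future C4a). The hub phenol, the acyl pyrazole and the lactone carry the same sense as the target at every stereocentre, with (4R) at the new centre of M in the lactone. One design change is made to the hub phenol: C8 of U, the most nucleophilic carbon of any benzylated flavan, carries a bromine, which costs no step because the same bromide serves the L branch and which leaves in the final hydrogenolysis. The three 3-hydroxyls differ strongly in hindrance (M most, L least), so the esters are placed one at a time, the M ester while its hydroxyl is the only free one.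

## Logic of the disconnections

**33 to 32.** The twenty-one O–CH2Ph bonds and the C8–Br bond of the upper unit are cut. All earlier chemistry then runs on non-oxidisable ethers, and the blocking bromine leaves without a step of its own. The forward step must be a neutral reduction that spares three esters and two doubly benzylic C–C bonds.

**32 to 31 and 28.** The ester C–O bond at O3 of the upper unit is cut. This hydroxyl, between the C2 aryl group and the C4 hub ring, is the slower of the two freed by desilylation, so its ester is made last and alone. The forward step must force a hindered secondary hydroxyl without disturbing the two esters already present.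

**31 to 30 and 28.** The ester C–O bond at O3 of the lower unit is cut. This hydroxyl has only a methylene group on its C4 side, so one equivalent of acid under mild conditions should be enough. The forward step must prefer this hydroxyl over the upper one; material acylated elsewhere is not lost, since it converges on 32.

**30 to 29.** The two O–Si bonds are cut. Silyl ethers on O3 of the upper and lower units are the only groups that pass the Lewis acid, the strong bases and the organomagnesium reagent and still come off without touching benzyl ethers. The forward step needs a fluoride source that spares the ester on the middle unit.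

**29 to 27 and 28.** The ester C–O bond at O3 of the middle unit is cut. No ester would survive the enolate, aluminium amide, Grignard and hydride steps, so none can enter before 27. In 27 the middle hydroxyl is the only free one, so the most hindered ester is made on a single site. The demand is acylation of a secondary hydroxyl flanked by the C2 aryl group and the C4 diarylmethine.

**27 to 26.** The O1–C2 bond of the middle unit is cut. The phenol oxygen already sits ortho to C4, so ring C becomes an open 1,2-diol. The forward step must displace a benzylic hydroxyl with clean inversion, which requires the anti-diol.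

**26 to 25.** The C2–H bond is cut, giving a ketone. The neighbouring free C3 hydroxyl allows chelation to set the carbinol; the forward step must be selective for the anti-diol.

**25 to 22 and 23, then 22 to 21.** The C2–aryl bond is cut so that ring B enters as a nucleophile on an acyl carbon. The amide C–N bond is then cut back to the lactone. The forward steps must stop at the ketone and must not disturb the aryl bromide.

**21 to 19.** The C3–O bond is cut. The lactone enolate is the one point where C3 can be oxygenated under the control of the fixed C4 centre. The demand is attack anti to the C4 aryl group on an enolate that can fragment.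

**19 to 10 and 17.** The C4–C4a bond and the acyl O1–C2 bond of the middle unit are cut. This removes the diarylmethine stereocentre and ring C at once and separates the molecule into an upper and a lower half of similar size. The forward step must find the carbon ortho to the one free hydroxyl, add it to a deactivated β-carbon with control of the face, and lactonise.

**17 to 15 and 16, 15 to 12 and 13, 12 to 4.** The acyl C–N bond, the Cα=Cβ bond and the C8–CHO bond are cut in turn. This leads back to the aryl bromide, whose bromine marks C8 unambiguously. The forward steps must give the E-alkene and must metalate without touching benzyl ethers.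

**10 to 9, 8, 7, then 7 to 5 and 6.** Two O–benzyl bonds and one O–Si bond on the hub ring are cut, then the C4–aryl bond of the upper unit. With the C3-symmetric triol as nucleophile only one constitution can form. The price is that the para hydroxyl must afterwards be told apart from the two ortho hydroxyls by size alone.

**5 to 4, 3, 2, 1.** The C4–O, O–Si, C8–Br and four O–benzyl bonds are cut. Both halves then come from one brominated, silylated building block, and all carried stereocentres come from the natural product.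

## Other disconnections considered

**Alternative 1:** The cut runs through ring A of the middle unit (C4a–C8a and C5–C6 new, C8–C8a broken and re-formed).

- **Forward step:** the cyclobutenone A2 (upper unit with its gallate on C2, benzyloxy on C3) is heated with the siloxyalkyne A3 in a Danheiser benzannulation. Ring opening gives a vinylketene; [2+2] addition to the alkyne, a second ring opening and six-electron closure then give the phenol A1.
- **In its favour:** the position of U (C6) and the roles of the three oxygens (O1 free, O5 silyl, O7 benzyl) follow from the connectivity of A2 and A3, with no regiochemical choice. On these two points it is better than the chosen plan, which spends steps 6 to 8 on the same differentiation. The neutral thermal conditions would also let the upper gallate be carried from the start, which is better than the late esterification of step 21. It forms three C–C bonds in one step against one C–C and one C–O bond in step 12.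
- **Against it:** it makes an arene that the chosen plan takes from phloroglucinol in one step, and it creates no stereocentre. C2, C3 and C4 of M and the bond to L would all remain, starting from an acetal carbon with nothing to control the diarylmethine. A2 needs a bond from C4 of a flavan to C2 of a cyclobutenone, for which no reliable method is at hand, and the ketene would be very crowded.
- **Comparison:** the steps to A2, and then from A1 to ring C of M, would outnumber those of the chosen plan.

**Alternative 2:** The cut is ring C of the upper unit (C4–C4a, C3–C4, O1–C2).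

- **Forward step:** a chiral phosphoric acid condenses the aldehyde A5 (M–L dimer, formyl at M-C6, bromine at M-C8) with the phenol A6 to an ortho-quinone methide. This adds the (Z)-enol gallate A7 in a [4+2] reaction to give A4.
- **In its favour:** one step would make three bonds, one ring and three stereocentres, and the upper gallate arrives with A7. The other two gallates would already be in place, so only a hydrogenolysis follows. The M–L bond would come from the classical 4→8 coupling, the best precedented bond in this family. On step economy after the key step and on the M–L bond it is better than the chosen plan, which needs steps 13 to 22 after its key step.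
- **Against it:** the formyl carbon of A5 lies between two benzyloxy groups on a very large dimer. The quinone methide would be stabilised by its electron-rich aryl group and could add a second molecule of A6. Enol esters are weak partners. The Z geometry gives 2,3-cis, but 3,4-trans needs one particular approach mode, and the catalyst would have to set three centres against the bias of the dimer through an ion pair. The scandium chelate of step 12 is better defined and sets one centre.
- **Comparison:** A5 itself needs blocking at C8 and formylation at C6 of a dimer, so the 4→6 selectivity is paid for there. The route would be shorter if its key step worked, but the risk is concentrated in it.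

**Alternative 3:** The cut is C3–O and O1–C2 of the middle unit.

- **Forward step:** the (Z)-alkene A9, with its ring A phenol silylated, is epoxidised by a chiral dioxirane (Shi epoxidation). After fluoride and acid the freed phenol opens the cis-epoxide at benzylic C2 with inversion (6-endo), giving A8 with a free C3 hydroxyl.
- **In its favour:** C2 and C3 come from one catalyst-controlled step and a stereospecific opening. That is fewer operations on ring C than steps 13 to 17. With no organometallic step, the upper and lower gallates could be carried and only one ester is added late, against three separate esterifications in steps 18, 20 and 21. On these counts it is better than the chosen plan.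
- **Against it:** it does nothing for C4. The diarylmethine must already be in A9, so this is an end game and not a route to the hard bond. A Z-alkene next to a diarylmethine is hard to make pure from a benzylic ylide. The dioxirane meets many electron-rich rings and must choose a face beside a bulky stereocentre. Ionisation of the p-alkoxybenzylic epoxide would erode the 2,3-cis relation; here it is the equal of the Mitsunobu closure of step 17, which has the same weakness.
- **Comparison:** the chosen plan uses the lactone carbonyl of 19 both to control C3 and to bring in ring B as a nucleophile, which avoids the alkene geometry problem at the cost of more steps.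

Key step: step 12

Remark 1: the structure alone does not show which enantiomer of the pybox ligand exposes the Si face of the β-carbon of 17. The route is written for the enantiomer that exposes this face, and a trial with 17 and a simple 3,5-dialkoxyphenol shows which one it is.

Remark 2: 3,4,5-tris(benzyloxy)benzoic acid (28, the benzylated form of gallic acid) and 4-bromo-1,2-bis(benzyloxy)benzene (23) are taken as purchased materials.

## Steps

**Step 1**
Reactants: 1 (−)-epicatechin
Product: 2 5,7,3',4'-tetra-O-benzyl-(−)-epicatechin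
Conditions: BnBr, K2CO3, DMF, 0 °C → rt, under argon
Reagents that add atoms: benzyl bromide BrCc1ccccc1
Why: Williamson etherification of the four phenols; K2CO3 does not deprotonate the secondary 3-OH, and the mild, oxygen-free conditions should avoid epimerisation at C2.

**Step 2**
Reactants: 2 5,7,3',4'-tetra-O-benzyl-(−)-epicatechin
Product: 3 8-bromo-5,7,3',4'-tetra-O-benzyl-(−)-epicatechin
Conditions: NBS, CH2Cl2, −78 °C → rt
Reagents that add atoms: N-bromosuccinimide O=C1CCC(=O)N1Br
Why: Electrophilic aromatic bromination; C8, between O1 and the 7-benzyloxy group, is the most nucleophilic and least hindered carbon of ring A, so one equivalent of NBS at low temperature should brominate it alone.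

**Step 3**
Reactants: 3 8-bromo-5,7,3',4'-tetra-O-benzyl-(−)-epicatechin
Product: 4 8-bromo-3-O-(tert-butyldimethylsilyl)-5,7,3',4'-tetra-O-benzyl-(−)-epicatechin
Conditions: TBSCl, imidazole, DMF, rt
Reagents that add atoms: tert-butyldimethylsilyl chloride CC(C)(C)[Si](C)(C)Cl
Why: Standard silylation of the secondary alcohol; the silyl ether survives the Lewis acid, base and organometallic steps and is removed by fluoride. Compound 4 serves both branches.

**Step 4**
Reactants: 4 8-bromo-3-O-(tert-butyldimethylsilyl)-5,7,3',4'-tetra-O-benzyl-(−)-epicatechin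
Product: 5 4β-(2-ethoxyethoxy) derivative of 4 (3,4-trans)
Conditions: DDQ, 2-ethoxyethanol, CH2Cl2, rt
Reagents that add atoms: 2-ethoxyethanol CCOCCO
Why: Oxidative benzylic etherification; DDQ abstracts hydride from C4, which is activated by the three ring A oxygens, and the alcohol captures the cation trans to the 3-silyloxy group. Unsubstituted benzyl ethers are not oxidised under these conditions.

**Step 5**
Reactants: 5 4β-(2-ethoxyethoxy) derivative of 4; 6 phloroglucinol
Product: 7 4β-(2,4,6-trihydroxyphenyl) derivative of 4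
Conditions: 6 (5 equiv), BF3·OEt2 (0.3 equiv), THF/CH2Cl2, −40 → 0 °C
Reagents that add atoms: none
Why: Friedel–Crafts alkylation through the ring A-stabilised C4 cation; attack anti to the 3-silyloxy and 2-aryl groups sets the 4β (3,4-trans) centre. The C3-symmetric nucleophile allows one constitution only, its excess suppresses double alkylation, and the C8 bromine stops self-condensation of 5.

**Step 6**
Reactants: 7 4β-(2,4,6-trihydroxyphenyl) derivative of 4
Product: 8 4β-[2,6-dihydroxy-4-(triisopropylsilyloxy)phenyl] derivative of 4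
Conditions: TIPSCl (1.05 equiv), imidazole, DMF, −20 → 0 °C
Reagents that add atoms: triisopropylsilyl chloride CC(C)[Si](Cl)(C(C)C)C(C)C
Why: Kinetic silylation with a bulky chlorosilane; the para hydroxyl has two hydrogen neighbours, whereas each ortho hydroxyl lies beside the flavan-4-yl group with its 3-silyloxy and 5-benzyloxy substituents.

**Step 7**
Reactants: 8 4β-[2,6-dihydroxy-4-(triisopropylsilyloxy)phenyl] derivative of 4
Product: 9 4β-[2,6-bis(benzyloxy)-4-(triisopropylsilyloxy)phenyl] derivative of 4
Conditions: BnBr, K2CO3, Bu4NI (cat.), dry acetone, 50 °C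
Reagents that add atoms: benzyl bromide BrCc1ccccc1
Why: Williamson etherification of the two remaining phenols; anhydrous carbonate in acetone should leave the aryl triisopropylsilyl ether and the alkyl silyl ether intact.

**Step 8**
Reactants: 9 4β-[2,6-bis(benzyloxy)-4-(triisopropylsilyloxy)phenyl] derivative of 4
Product: 10 hub phenol, 4β-[2,6-bis(benzyloxy)-4-hydroxyphenyl] derivative of 4
Conditions: Bu4NF, AcOH, THF, 0 °C
Reagents that add atoms: none
Why: Fluoride cleaves an aryl silyl ether far faster than a hindered secondary alkyl silyl ether; acetic acid buffers the phenoxide.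

**Step 9**
Reactants: 4 8-bromo-3-O-(tert-butyldimethylsilyl)-5,7,3',4'-tetra-O-benzyl-(−)-epicatechin
Product: 12 3-O-(tert-butyldimethylsilyl)-5,7,3',4'-tetra-O-benzyl-(−)-epicatechin-8-carbaldehyde, via 8-lithio intermediate 11 (not isolated)
Conditions: n-BuLi, THF, −78 °C; DMF, −78 → 0 °C; aq NH4Cl
Reagents that add atoms: n-butyllithium [Li]CCCC (lithium in 11 only); N,N-dimethylformamide CN(C)C=O
Why: Bromine–lithium exchange at −78 °C gives the aryllithium flanked by two oxygens, which DMF formylates (Bouveault formylation); benzyl ethers are not metalated at this temperature.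

**Step 10**
Reactants: 12 3-O-(tert-butyldimethylsilyl)-5,7,3',4'-tetra-O-benzyl-(−)-epicatechin-8-carbaldehyde; 13 malonic acid
Product: 15 (E)-3-(lower unit-8-yl)acrylic acid, via arylidenemalonic acid 14 (not isolated)
Conditions: pyridine, piperidine (cat.), 90 °C
Reagents that add atoms: none
Why: Knoevenagel–Doebner condensation; the arylidenemalonic acid loses CO2 on heating in pyridine and gives the E acid under thermodynamic control, as with other 2,6-dialkoxybenzaldehydes.

**Step 11**
Reactants: 15 (E)-3-(lower unit-8-yl)acrylic acid; 16 3,5-dimethylpyrazole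
Product: 17 (E)-1-(3,5-dimethylpyrazol-1-yl)-3-(lower unit-8-yl)prop-2-en-1-one
Conditions: EDC·HCl, DMAP (cat.), CH2Cl2, rt
Reagents that add atoms: none
Why: Carbodiimide-mediated N-acylation of the pyrazole; the product is an activated amide whose carbonyl oxygen and N2 can bind one metal centre.

**Step 12**
Reactants: 10 hub phenol; 17 (E)-1-(3,5-dimethylpyrazol-1-yl)-3-(lower unit-8-yl)prop-2-en-1-one
Product: 19 (4R)-4-(lower unit-8-yl)-3,4-dihydrocoumarin carrying the upper unit at C6 and benzyloxy groups at C5 and C7, via conjugate adduct 18 (not isolated)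
Conditions: Sc(OTf)3 (10 mol%), inda-pybox (12 mol%, enantiomer that gives the required C4 configuration), 4 Å MS, CH2Cl2, −20 °C → rt
Reagents that add atoms: none
Why: Proposed new method: Sc(OTf)3 held by the tridentate pybox chelates 17 through the carbonyl oxygen and pyrazole N2, which lowers the LUMO of the enoyl unit enough to offset the donor effect of the trioxygenated aryl group on the β-carbon; the carbon ortho to the free hydroxyl of 10 adds to this β-carbon (Friedel–Crafts conjugate addition) and rearomatises to 18. The phenol next to the new bond then attacks the scandium-activated acyl pyrazole and expels 3,5-dimethylpyrazole, a 6-exo-trig acyl substitution that closes the lactone (ring C of the middle unit), makes the C–C bond formation irreversible and frees the catalyst. The closest known reaction type is the chiral Lewis acid-catalysed Friedel–Crafts alkylation–lactonisation of electron-rich phenols with α,β-unsaturated acyl azoles or β,γ-unsaturated α-ketoesters to 4-substituted dihydrocoumarins; new here are the doubly ortho-substituted β-aryl group and the size of both partners. The one new stereocentre, C4, is set by the ligand, which has to expose the Si face of the β-carbon (lower-unit aryl, Cα, H counterclockwise) to give (4R); the existing stereocentres lie four or more bonds from the reacting atoms. Site selectivity rests on three features of 10: the free hydroxyl activates only its two ortho carbons; these are exchanged by rotation about the C4–aryl bond, so either one gives the 4→6 pattern; and the next best nucleophilic carbon, C8 of the upper unit, carries bromine. C-alkylation must come before O-acylation, which the low temperature and the two-point binding should favour.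

**Step 13**
Reactants: 19 (4R)-dihydrocoumarin
Product: 21 (3R,4R)-3-hydroxy-dihydrocoumarin, via potassium enolate 20 (not isolated)
Conditions: KN(SiMe3)2, THF, −78 °C; 2-(phenylsulfonyl)-3-phenyloxaziridine, −78 °C; aq NH4Cl
Reagents that add atoms: potassium bis(trimethylsilyl)amide C[Si](C)(C)N([K])[Si](C)(C)C (potassium in 20 only); 2-(phenylsulfonyl)-3-phenyloxaziridine O=S(=O)(c1ccccc1)N1OC1c1ccccc1
Why: Davis oxidation of the lactone enolate; the C4 aryl group, pseudoaxial to avoid the 5-benzyloxy group, covers one face, so oxygen should enter anti and give the 3,4-trans relation of the target.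

**Step 14**
Reactants: 21 (3R,4R)-3-hydroxy-dihydrocoumarin
Product: 22 N-methoxy-N-methyl amide with free ring A phenol and free C3 hydroxyl
Conditions: MeNH(OMe)·HCl, AlMe3, CH2Cl2, 0 °C → rt; aq potassium sodium tartrate
Reagents that add atoms: N,O-dimethylhydroxylamine hydrochloride CNOC.Cl
Why: Weinreb aminolysis of an activated aryl ester by the aluminium amide; it frees the O1 phenol and gives an acyl group that takes up one equivalent of carbon nucleophile only, which the lactone itself would not.

**Step 15**
Reactants: 22 N-methoxy-N-methyl amide; 23 4-bromo-1,2-bis(benzyloxy)benzene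
Product: 25 α-hydroxy aryl ketone (C2 carbonyl of the middle unit), via aryl Grignard reagent 24 (not isolated)
Conditions: 23 (5 equiv), Mg, THF, 50 °C; then 22, THF, 0 °C → rt; aq NH4Cl
Reagents that add atoms: magnesium [Mg] (in 24 only)
Why: Grignard addition to a Weinreb amide stops at the chelated tetrahedral intermediate and gives the ketone on work-up; two equivalents of reagent are used up by the phenol and the C3 hydroxyl. A Grignard reagent, unlike an aryllithium, does not exchange with the C8 bromide.

**Step 16**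
Reactants: 25 α-hydroxy aryl ketone
Product: 26 anti-1,2-diol, (2S,3R,4R) in flavan numbering of the middle unit
Conditions: Zn(BH4)2, Et2O/THF, −20 °C; aq NH4Cl
Reagents that add atoms: none
Why: Chelation-controlled reduction (Cram chelate model); zinc bridges the carbonyl and the C3 hydroxyl oxygens, and hydride attacks the face away from the diarylmethine substituent, which gives the anti-diol.

**Step 17**
Reactants: 26 anti-1,2-diol
Product: 27 protected trimer with free C3 hydroxyl on the middle unit (2R,3R,4R)
Conditions: PPh3, DIAD, THF, 0 °C → rt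
Reagents that add atoms: none
Why: Intramolecular Mitsunobu etherification; the phenol is the only acidic partner and displaces the activated benzylic hydroxyl in a 6-exo-tet closure with inversion, which turns the anti-diol into the 2,3-cis ring. The more hindered C3 hydroxyl stays free.

**Step 18**
Reactants: 27 protected trimer with free C3 hydroxyl on the middle unit; 28 3,4,5-tris(benzyloxy)benzoic acid
Product: 29 middle-unit 3-O-[3,4,5-tris(benzyloxy)benzoyl] ester of 27, silyl ethers on the upper and lower units kept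
Conditions: DCC, DMAP, CH2Cl2, rt → 40 °C (28 in excess)
Reagents that add atoms: none
Why: Steglich esterification; the middle 3-hydroxyl is the only free hydroxyl of 27, so the most hindered of the three esters can be forced with excess activated acid on a single site while the other two positions are still silylated.

**Step 19**
Reactants: 29 middle-unit 3-O-gallate with silyl ethers on the upper and lower units
Product: 30 diol with free 3-hydroxyls on the upper and lower units and the benzylated gallate on the middle unit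
Conditions: HF·pyridine, pyridine, THF, 0 °C → rt
Reagents that add atoms: none
Why: Fluoride cleavage of the two secondary silyl ethers under buffered, non-basic conditions that do not hydrolyse an aryl carboxylate ester; the ester has no free hydroxyl in its own unit, so it cannot migrate, and benzyl ethers and the aryl bromide are inert.

**Step 20**
Reactants: 30 diol with the middle-unit gallate; 28 3,4,5-tris(benzyloxy)benzoic acid
Product: 31 lower- and middle-unit 3-O-digallate with free 3-hydroxyl on the upper unit
Conditions: 28 (1.1 equiv), DCC, DMAP (cat.), CH2Cl2, −10 → 0 °C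
Reagents that add atoms: none
Why: Site-selective Steglich esterification; the lower 3-hydroxyl has a methylene group at C4, whereas the upper one lies between the C2 aryl group and the C4 hub ring with its two ortho benzyloxy groups, so the bulky acylpyridinium should take the lower hydroxyl first. Staging keeps the excess of activated acid small, and material esterified at the upper or at both hydroxyls is not lost, because step 21 turns it into the same product.

**Step 21**
Reactants: 31 lower- and middle-unit digallate; 28 3,4,5-tris(benzyloxy)benzoic acid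
Product: 32 perbenzylated tris-gallate with bromine at C8 of the upper unit
Conditions: DCC, DMAP (1 equiv), CH2Cl2, 40 °C (28 in excess)
Reagents that add atoms: none
Why: Steglich esterification of the last, hindered hydroxyl under forcing conditions; it is the same kind of alcohol as the 3-hydroxyl of 4-arylflavan-3-ols, which are acylated in this way, and the two esters already present are inert to the acylpyridinium.

**Step 22**
Reactants: 32 perbenzylated tris-gallate
Product: 33 CNP0183218.1, epicatechin 3-O-gallate-(4β→6)-epicatechin 3-O-gallate-(4β→8)-epicatechin 3-O-gallate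
Conditions: H2 (1 atm), Pd(OH)2/C, Et3N (1.1 equiv), THF/MeOH/H2O, rt
Reagents that add atoms: none
Why: Hydrogenolysis of the twenty-one benzyl ethers and of the aryl C–Br bond in one operation; one equivalent of triethylamine takes up the HBr and is consumed as its salt, so it does not retard the ether cleavage. The esters and the two interflavan C–C bonds are not cleaved under these neutral conditions.

## Compound list

1 | (−)-epicatechin | O[C@@H]1Cc2c(O)cc(O)cc2O[C@@H]1c1ccc(O)c(O)c1 | starting material

2 | 5,7,3',4'-tetra-O-benzyl-(−)-epicatechin | O[C@@H]1Cc2c(OCc5ccccc5)cc(OCc5ccccc5)cc2O[C@@H]1c1ccc(OCc5ccccc5)c(OCc5ccccc5)c1 | intermediate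

3 | 8-bromo-5,7,3',4'-tetra-O-benzyl-(−)-epicatechin | O[C@@H]1Cc2c(OCc5ccccc5)cc(OCc5ccccc5)c(Br)c2O[C@@H]1c1ccc(OCc5ccccc5)c(OCc5ccccc5)c1 | intermediate

4 | 8-bromo-3-O-(tert-butyldimethylsilyl)-5,7,3',4'-tetra-O-benzyl-(−)-epicatechin | CC(C)(C)[Si](C)(C)O[C@@H]1Cc2c(OCc5ccccc5)cc(OCc5ccccc5)c(Br)c2O[C@@H]1c1ccc(OCc5ccccc5)c(OCc5ccccc5)c1 | intermediate

5 | 4β-(2-ethoxyethoxy) derivative of 4 | CC(C)(C)[Si](C)(C)O[C@@H]1[C@@H](OCCOCC)c2c(OCc5ccccc5)cc(OCc5ccccc5)c(Br)c2O[C@@H]1c1ccc(OCc5ccccc5)c(OCc5ccccc5)c1 | intermediate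

6 | phloroglucinol | Oc1cc(O)cc(O)c1 | starting material

7 | 4β-(2,4,6-trihydroxyphenyl) derivative of 4 | CC(C)(C)[Si](C)(C)O[C@@H]1[C@@H](c2c(O)cc(O)cc2O)c2c(OCc5ccccc5)cc(OCc5ccccc5)c(Br)c2O[C@@H]1c1ccc(OCc5ccccc5)c(OCc5ccccc5)c1 | intermediate

8 | 4β-[2,6-dihydroxy-4-(triisopropylsilyloxy)phenyl] derivative of 4 | CC(C)(C)[Si](C)(C)O[C@@H]1[C@@H](c2c(O)cc(O[Si](C(C)C)(C(C)C)C(C)C)cc2O)c2c(OCc5ccccc5)cc(OCc5ccccc5)c(Br)c2O[C@@H]1c1ccc(OCc5ccccc5)c(OCc5ccccc5)c1 | intermediate

9 | 4β-[2,6-bis(benzyloxy)-4-(triisopropylsilyloxy)phenyl] derivative of 4 | CC(C)(C)[Si](C)(C)O[C@@H]1[C@@H](c2c(OCc5ccccc5)cc(O[Si](C(C)C)(C(C)C)C(C)C)cc2OCc5ccccc5)c2c(OCc5ccccc5)cc(OCc5ccccc5)c(Br)c2O[C@@H]1c1ccc(OCc5ccccc5)c(OCc5ccccc5)c1 | intermediate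

10 | hub phenol, 4β-[2,6-bis(benzyloxy)-4-hydroxyphenyl] derivative of 4 | CC(C)(C)[Si](C)(C)O[C@@H]1[C@@H](c2c(OCc5ccccc5)cc(O)cc2OCc5ccccc5)c2c(OCc5ccccc5)cc(OCc5ccccc5)c(Br)c2O[C@@H]1c1ccc(OCc5ccccc5)c(OCc5ccccc5)c1 | intermediate

11 | 8-lithio-3-O-(tert-butyldimethylsilyl)-5,7,3',4'-tetra-O-benzyl-(−)-epicatechin | CC(C)(C)[Si](C)(C)O[C@@H]1Cc2c(OCc5ccccc5)cc(OCc5ccccc5)c([Li])c2O[C@@H]1c1ccc(OCc5ccccc5)c(OCc5ccccc5)c1 | intermediate (not isolated)

12 | 3-O-(tert-butyldimethylsilyl)-5,7,3',4'-tetra-O-benzyl-(−)-epicatechin-8-carbaldehyde | CC(C)(C)[Si](C)(C)O[C@@H]1Cc2c(OCc5ccccc5)cc(OCc5ccccc5)c(C=O)c2O[C@@H]1c1ccc(OCc5ccccc5)c(OCc5ccccc5)c1 | intermediate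

13 | malonic acid | O=C(O)CC(=O)O | starting material

14 | [(lower unit-8-yl)methylidene]malonic acid | CC(C)(C)[Si](C)(C)O[C@@H]1Cc2c(OCc5ccccc5)cc(OCc5ccccc5)c(C=C(C(=O)O)C(=O)O)c2O[C@@H]1c1ccc(OCc5ccccc5)c(OCc5ccccc5)c1 | intermediate (not isolated)

15 | (E)-3-(lower unit-8-yl)acrylic acid | CC(C)(C)[Si](C)(C)O[C@@H]1Cc2c(OCc5ccccc5)cc(OCc5ccccc5)c(/C=C/C(=O)O)c2O[C@@H]1c1ccc(OCc5ccccc5)c(OCc5ccccc5)c1 | intermediate

16 | 3,5-dimethylpyrazole | Cc1cc(C)[nH]n1 | starting material

17 | (E)-1-(3,5-dimethylpyrazol-1-yl)-3-(lower unit-8-yl)prop-2-en-1-one | O=C(/C=C/c2c(OCc5ccccc5)cc(OCc5ccccc5)c4c2O[C@H](c2ccc(OCc5ccccc5)c(OCc5ccccc5)c2)[C@H](O[Si](C)(C)C(C)(C)C)C4)n1nc(C)cc1C | intermediate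

18 | conjugate adduct, (3R)-3-(hub aryl)-3-(lower unit-8-yl)propanoyl pyrazole with free phenol | CC(C)(C)[Si](C)(C)O[C@@H]1[C@@H](c2c(OCc5ccccc5)cc(O)c(c2OCc5ccccc5)[C@H](c2c(OCc5ccccc5)cc(OCc5ccccc5)c4c2O[C@H](c2ccc(OCc5ccccc5)c(OCc5ccccc5)c2)[C@H](O[Si](C)(C)C(C)(C)C)C4)CC(=O)n2nc(C)cc2C)c2c(OCc5ccccc5)cc(OCc5ccccc5)c(Br)c2O[C@@H]1c1ccc(OCc5ccccc5)c(OCc5ccccc5)c1 | intermediate (not isolated)

19 | (4R)-4-(lower unit-8-yl)-5,7-bis(benzyloxy)-6-(upper unit-4-yl)-3,4-dihydrocoumarin | CC(C)(C)[Si](C)(C)O[C@@H]1[C@@H](c2c(OCc5ccccc5)cc3c(c2OCc5ccccc5)[C@H](c2c(OCc5ccccc5)cc(OCc5ccccc5)c4c2O[C@H](c2ccc(OCc5ccccc5)c(OCc5ccccc5)c2)[C@H](O[Si](C)(C)C(C)(C)C)C4)CC(=O)O3)c2c(OCc5ccccc5)cc(OCc5ccccc5)c(Br)c2O[C@@H]1c1ccc(OCc5ccccc5)c(OCc5ccccc5)c1 | intermediate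

20 | potassium enolate of 19 | [K+].CC(C)(C)[Si](C)(C)O[C@@H]1[C@@H](c2c(OCc5ccccc5)cc3c(c2OCc5ccccc5)[C@H](c2c(OCc5ccccc5)cc(OCc5ccccc5)c4c2O[C@H](c2ccc(OCc5ccccc5)c(OCc5ccccc5)c2)[C@H](O[Si](C)(C)C(C)(C)C)C4)C=C([O-])O3)c2c(OCc5ccccc5)cc(OCc5ccccc5)c(Br)c2O[C@@H]1c1ccc(OCc5ccccc5)c(OCc5ccccc5)c1 | intermediate (not isolated)

21 | (3R,4R)-3-hydroxy derivative of 19 | CC(C)(C)[Si](C)(C)O[C@@H]1[C@@H](c2c(OCc5ccccc5)cc3c(c2OCc5ccccc5)[C@H](c2c(OCc5ccccc5)cc(OCc5ccccc5)c4c2O[C@H](c2ccc(OCc5ccccc5)c(OCc5ccccc5)c2)[C@H](O[Si](C)(C)C(C)(C)C)C4)[C@@H](O)C(=O)O3)c2c(OCc5ccccc5)cc(OCc5ccccc5)c(Br)c2O[C@@H]1c1ccc(OCc5ccccc5)c(OCc5ccccc5)c1 | intermediate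

22 | N-methoxy-N-methyl amide from 21, free phenol and free C3 hydroxyl | CC(C)(C)[Si](C)(C)O[C@@H]1[C@@H](c2c(OCc5ccccc5)cc(O)c(c2OCc5ccccc5)[C@H](c2c(OCc5ccccc5)cc(OCc5ccccc5)c4c2O[C@H](c2ccc(OCc5ccccc5)c(OCc5ccccc5)c2)[C@H](O[Si](C)(C)C(C)(C)C)C4)[C@@H](O)C(=O)N(C)OC)c2c(OCc5ccccc5)cc(OCc5ccccc5)c(Br)c2O[C@@H]1c1ccc(OCc5ccccc5)c(OCc5ccccc5)c1 | intermediate

23 | 4-bromo-1,2-bis(benzyloxy)benzene | Brc1ccc(OCc2ccccc2)c(OCc2ccccc2)c1 | starting material

24 | 3,4-bis(benzyloxy)phenylmagnesium bromide | Br[Mg]c1ccc(OCc2ccccc2)c(OCc2ccccc2)c1 | intermediate (not isolated)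

25 | α-hydroxy 3,4-bis(benzyloxy)phenyl ketone | CC(C)(C)[Si](C)(C)O[C@@H]1[C@@H](c2c(OCc5ccccc5)cc(O)c(c2OCc5ccccc5)[C@H](c2c(OCc5ccccc5)cc(OCc5ccccc5)c4c2O[C@H](c2ccc(OCc5ccccc5)c(OCc5ccccc5)c2)[C@H](O[Si](C)(C)C(C)(C)C)C4)[C@@H](O)C(=O)c2ccc(OCc5ccccc5)c(OCc5ccccc5)c2)c2c(OCc5ccccc5)cc(OCc5ccccc5)c(Br)c2O[C@@H]1c1ccc(OCc5ccccc5)c(OCc5ccccc5)c1 | intermediate

26 | anti-1,2-diol, (2S,3R,4R) in flavan numbering | CC(C)(C)[Si](C)(C)O[C@@H]1[C@@H](c2c(OCc5ccccc5)cc(O)c(c2OCc5ccccc5)[C@H](c2c(OCc5ccccc5)cc(OCc5ccccc5)c4c2O[C@H](c2ccc(OCc5ccccc5)c(OCc5ccccc5)c2)[C@H](O[Si](C)(C)C(C)(C)C)C4)[C@@H](O)[C@@H](O)c2ccc(OCc5ccccc5)c(OCc5ccccc5)c2)c2c(OCc5ccccc5)cc(OCc5ccccc5)c(Br)c2O[C@@H]1c1ccc(OCc5ccccc5)c(OCc5ccccc5)c1 | intermediate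

27 | protected trimer, free C3 hydroxyl on the middle unit, silyl ethers on the upper and lower units | CC(C)(C)[Si](C)(C)O[C@@H]1[C@@H](c2c(OCc5ccccc5)cc3c(c2OCc5ccccc5)[C@H](c2c(OCc5ccccc5)cc(OCc5ccccc5)c4c2O[C@H](c2ccc(OCc5ccccc5)c(OCc5ccccc5)c2)[C@H](O[Si](C)(C)C(C)(C)C)C4)[C@@H](O)[C@@H](c2ccc(OCc5ccccc5)c(OCc5ccccc5)c2)O3)c2c(OCc5ccccc5)cc(OCc5ccccc5)c(Br)c2O[C@@H]1c1ccc(OCc5ccccc5)c(OCc5ccccc5)c1 | intermediate

28 | 3,4,5-tris(benzyloxy)benzoic acid | O=C(O)c1cc(OCc2ccccc2)c(OCc2ccccc2)c(OCc2ccccc2)c1 | starting material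

29 | middle-unit 3-O-[3,4,5-tris(benzyloxy)benzoyl] ester of 27, silyl ethers on the upper and lower units | CC(C)(C)[Si](C)(C)O[C@@H]1[C@@H](c2c(OCc5ccccc5)cc3c(c2OCc5ccccc5)[C@H](c2c(OCc5ccccc5)cc(OCc5ccccc5)c4c2O[C@H](c2ccc(OCc5ccccc5)c(OCc5ccccc5)c2)[C@H](O[Si](C)(C)C(C)(C)C)C4)[C@@H](OC(=O)c2cc(OCc5ccccc5)c(OCc5ccccc5)c(OCc5ccccc5)c2)[C@@H](c2ccc(OCc5ccccc5)c(OCc5ccccc5)c2)O3)c2c(OCc5ccccc5)cc(OCc5ccccc5)c(Br)c2O[C@@H]1c1ccc(OCc5ccccc5)c(OCc5ccccc5)c1 | intermediate

30 | perbenzylated 8-bromo trimer, middle-unit 3-O-gallate, free 3-hydroxyls on the upper and lower units | O[C@@H]1[C@@H](c2c(OCc5ccccc5)cc3c(c2OCc5ccccc5)[C@H](c2c(OCc5ccccc5)cc(OCc5ccccc5)c4c2O[C@H](c2ccc(OCc5ccccc5)c(OCc5ccccc5)c2)[C@H](O)C4)[C@@H](OC(=O)c2cc(OCc5ccccc5)c(OCc5ccccc5)c(OCc5ccccc5)c2)[C@@H](c2ccc(OCc5ccccc5)c(OCc5ccccc5)c2)O3)c2c(OCc5ccccc5)cc(OCc5ccccc5)c(Br)c2O[C@@H]1c1ccc(OCc5ccccc5)c(OCc5ccccc5)c1 | intermediate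

31 | perbenzylated 8-bromo trimer, lower- and middle-unit 3-O-gallates, free 3-hydroxyl on the upper unit | O[C@@H]1[C@@H](c2c(OCc5ccccc5)cc3c(c2OCc5ccccc5)[C@H](c2c(OCc5ccccc5)cc(OCc5ccccc5)c4c2O[C@H](c2ccc(OCc5ccccc5)c(OCc5ccccc5)c2)[C@H](OC(=O)c2cc(OCc5ccccc5)c(OCc5ccccc5)c(OCc5ccccc5)c2)C4)[C@@H](OC(=O)c2cc(OCc5ccccc5)c(OCc5ccccc5)c(OCc5ccccc5)c2)[C@@H](c2ccc(OCc5ccccc5)c(OCc5ccccc5)c2)O3)c2c(OCc5ccccc5)cc(OCc5ccccc5)c(Br)c2O[C@@H]1c1ccc(OCc5ccccc5)c(OCc5ccccc5)c1 | intermediate

32 | perbenzylated tris-gallate with bromine at C8 of the upper unit | O=C(O[C@@H]1[C@@H](c2c(OCc5ccccc5)cc3c(c2OCc5ccccc5)[C@H](c2c(OCc5ccccc5)cc(OCc5ccccc5)c4c2O[C@H](c2ccc(OCc5ccccc5)c(OCc5ccccc5)c2)[C@H](OC(=O)c2cc(OCc5ccccc5)c(OCc5ccccc5)c(OCc5ccccc5)c2)C4)[C@@H](OC(=O)c2cc(OCc5ccccc5)c(OCc5ccccc5)c(OCc5ccccc5)c2)[C@@H](c2ccc(OCc5ccccc5)c(OCc5ccccc5)c2)O3)c2c(OCc5ccccc5)cc(OCc5ccccc5)c(Br)c2O[C@@H]1c1ccc(OCc5ccccc5)c(OCc5ccccc5)c1)c1cc(OCc5ccccc5)c(OCc5ccccc5)c(OCc5ccccc5)c1 | intermediate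

33 | CNP0183218.1 | O=C(O[C@@H]1[C@@H](c2c(O)cc3c(c2O)[C@H](c2c(O)cc(O)c4c2O[C@H](c2ccc(O)c(O)c2)[C@H](OC(=O)c2cc(O)c(O)c(O)c2)C4)[C@@H](OC(=O)c2cc(O)c(O)c(O)c2)[C@@H](c2ccc(O)c(O)c2)O3)c2c(O)cc(O)cc2O[C@@H]1c1ccc(O)c(O)c1)c1cc(O)c(O)c(O)c1 | target

## Step count and least certain steps

Total step count: 22. Longest linear sequence: 19 steps (steps 1 to 8, then 12 to 22); the lower-unit branch (steps 9 to 11) joins at step 12.

**Step 12 (key step).** Several processes could defeat it.

- Conjugate addition may be slow, because the β-carbon of 17 is deactivated by a trioxygenated aryl group and flanked by two ortho substituents.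
- O-acylation of the phenol may precede C–C bond formation; a ligand-free hydroarylation would then erode the facial selectivity.
- The ligand may be mismatched with the two chiral partners.
- The released pyrazole may hold back the catalyst.
- Triflic acid traces may reverse the upper interflavan bond by ipso protonation of the hub ring.

The fallback uses known reactions only. It sets out from 10 and 4 and comes back at 19.

- Compound 10 is ortho-formylated (MgCl2, Et3N, paraformaldehyde, MeCN, reflux) to the salicylaldehyde F1.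
- A Z-selective Still–Gennari olefination (methyl bis(2,2,2-trifluoroethyl)phosphonoacetate, KN(SiMe3)2, 18-crown-6, THF, −78 °C → rt) gives the cis-cinnamate, which lactonises in the flask to the coumarin F2.
- The aryllithium 11, made from 4 as in step 9, is quenched with B(OMe)3 and hydrolysed to the boronic acid F3.
- A Hayashi–Miyaura conjugate addition of F3 to F2 (Rh(acac)(C2H4)2, the SEGPHOS enantiomer that gives (4R), dioxane/H2O, 60 °C) leads to 19. This reaction type is established for coumarins and gives 4-arylchroman-2-ones.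

The fallback costs three more operations. Its own weak points are the hindered 5-benzyloxycoumarin and protodeboronation of the 2,6-dioxygenated boronic acid.

**Step 17.** The activated benzylic hydroxyl bears a p-benzyloxyphenyl group and may ionise before the phenol attacks, which would lose the stereospecificity at C2 in favour of the 2,3-trans ring. Activation of the C3 hydroxyl, or passage through an epoxide, would have the same effect. The fallback sets out from 26 and comes back at 27. Compound 26 is heated with HC(OEt)3 and pyridinium p-toluenesulfonate in 1,2-dichloroethane at 60 °C. The cyclic orthoformate ionises to a 1,3-dioxolan-2-ylium ion, which the phenol opens at the benzylic carbon with inversion to give the 3-O-formate F4. K2CO3 in MeOH then gives 27. In this mode the leaving group is tied to C3 and cannot form an epoxide.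

**Step 13.** The enolate of an aryl lactone can expel the phenoxide and form a ketene. The facial bias of the C4 aryl group may be incomplete, and the sulfonimine by-product can add to the enolate. The fallback sets out from 19 and comes back at 21. KN(SiMe3)2 is added to 19 and Me3SiCl at −78 °C, so that the enolate is trapped as it forms, giving the silyl ketene acetal F5. Rubottom oxidation (mCPBA, NaHCO3, CH2Cl2, −40 °C) delivers oxygen to the same open face and gives the α-silyloxy lactone F6, which aqueous citric acid in THF converts to 21.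

**Step 6.** Silylation may occur at an ortho hydroxyl or twice, after which the wrong isomer would be carried through the benzylation. The fallback sets out from 5 and comes back at 9. Purchased 3,5-bis(benzyloxy)phenol F7 is silylated (TIPSCl, imidazole, DMF) to the ether F8. F8 is coupled with 5 (BF3·OEt2 cat., CH2Cl2, −78 °C) at the carbon between the two benzyloxy groups, para to the shielding silyloxy group, to give 9 directly. This is two steps shorter, but the regiochemistry then rests on the bulk of the silyl group alone, and the isomers would have to be separated.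

Step 20 relies on a rate difference between two hydroxyls. It is not listed among the least certain steps, because material esterified at the other hydroxyl or at both is carried into step 21 and ends as 32.

## Further compounds

F1 | step 12 | salicylaldehyde from 10 (formyl ortho to the free hydroxyl) | CC(C)(C)[Si](C)(C)O[C@@H]1[C@@H](c2c(OCc5ccccc5)cc(O)c(C=O)c2OCc5ccccc5)c2c(OCc5ccccc5)cc(OCc5ccccc5)c(Br)c2O[C@@H]1c1ccc(OCc5ccccc5)c(OCc5ccccc5)c1

F2 | step 12 | 5,7-bis(benzyloxy)-6-(upper unit-4-yl)coumarin | CC(C)(C)[Si](C)(C)O[C@@H]1[C@@H](c2c(OCc5ccccc5)cc3c(c2OCc5ccccc5)C=CC(=O)O3)c2c(OCc5ccccc5)cc(OCc5ccccc5)c(Br)c2O[C@@H]1c1ccc(OCc5ccccc5)c(OCc5ccccc5)c1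

F3 | step 12 | 3-O-(tert-butyldimethylsilyl)-5,7,3',4'-tetra-O-benzyl-(−)-epicatechin-8-boronic acid | CC(C)(C)[Si](C)(C)O[C@@H]1Cc2c(OCc5ccccc5)cc(OCc5ccccc5)c(B(O)O)c2O[C@@H]1c1ccc(OCc5ccccc5)c(OCc5ccccc5)c1

F4 | step 17 | 3-O-formate of 27 | CC(C)(C)[Si](C)(C)O[C@@H]1[C@@H](c2c(OCc5ccccc5)cc3c(c2OCc5ccccc5)[C@H](c2c(OCc5ccccc5)cc(OCc5ccccc5)c4c2O[C@H](c2ccc(OCc5ccccc5)c(OCc5ccccc5)c2)[C@H](O[Si](C)(C)C(C)(C)C)C4)[C@@H](OC=O)[C@@H](c2ccc(OCc5ccccc5)c(OCc5ccccc5)c2)O3)c2c(OCc5ccccc5)cc(OCc5ccccc5)c(Br)c2O[C@@H]1c1ccc(OCc5ccccc5)c(OCc5ccccc5)c1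

F5 | step 13 | trimethylsilyl ketene acetal of 19 | CC(C)(C)[Si](C)(C)O[C@@H]1[C@@H](c2c(OCc5ccccc5)cc3c(c2OCc5ccccc5)[C@H](c2c(OCc5ccccc5)cc(OCc5ccccc5)c4c2O[C@H](c2ccc(OCc5ccccc5)c(OCc5ccccc5)c2)[C@H](O[Si](C)(C)C(C)(C)C)C4)C=C(O[Si](C)(C)C)O3)c2c(OCc5ccccc5)cc(OCc5ccccc5)c(Br)c2O[C@@H]1c1ccc(OCc5ccccc5)c(OCc5ccccc5)c1

F6 | step 13 | 3-O-trimethylsilyl ether of 21 | CC(C)(C)[Si](C)(C)O[C@@H]1[C@@H](c2c(OCc5ccccc5)cc3c(c2OCc5ccccc5)[C@H](c2c(OCc5ccccc5)cc(OCc5ccccc5)c4c2O[C@H](c2ccc(OCc5ccccc5)c(OCc5ccccc5)c2)[C@H](O[Si](C)(C)C(C)(C)C)C4)[C@@H](O[Si](C)(C)C)C(=O)O3)c2c(OCc5ccccc5)cc(OCc5ccccc5)c(Br)c2O[C@@H]1c1ccc(OCc5ccccc5)c(OCc5ccccc5)c1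

F7 | step 6 | 3,5-bis(benzyloxy)phenol | Oc1cc(OCc2ccccc2)cc(OCc2ccccc2)c1

F8 | step 6 | [3,5-bis(benzyloxy)phenoxy]triisopropylsilane | CC(C)[Si](Oc1cc(OCc2ccccc2)cc(OCc2ccccc2)c1)(C(C)C)C(C)C

A1 | alternative 1 | ring A phenol of the middle unit carrying the galloylated upper unit, free O1 hydroxyl, C4 dimethyl acetal, O5 triisopropylsilyl, O7 benzyl | O=C(O[C@@H]1[C@@H](c2c(OCc5ccccc5)cc(O)c(C(OC)OC)c2O[Si](C(C)C)(C(C)C)C(C)C)c2c(OCc5ccccc5)cc(OCc5ccccc5)cc2O[C@@H]1c1ccc(OCc5ccccc5)c(OCc5ccccc5)c1)c1cc(OCc5ccccc5)c(OCc5ccccc5)c(OCc5ccccc5)c1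

A2 | alternative 1 | 3-(benzyloxy)-2-(galloylated upper unit-4-yl)cyclobut-2-en-1-one | O=C(O[C@@H]1[C@@H](C2=C(OCc5ccccc5)CC2=O)c2c(OCc5ccccc5)cc(OCc5ccccc5)cc2O[C@@H]1c1ccc(OCc5ccccc5)c(OCc5ccccc5)c1)c1cc(OCc5ccccc5)c(OCc5ccccc5)c(OCc5ccccc5)c1

A3 | alternative 1 | 3,3-dimethoxy-1-(triisopropylsilyloxy)prop-1-yne | COC(OC)C#CO[Si](C(C)C)(C(C)C)C(C)C

A4 | alternative 2 | perbenzylated target with bromine at C8 of the middle unit | O=C(O[C@@H]1[C@@H](c2c(OCc5ccccc5)c(Br)c3c(c2OCc5ccccc5)[C@H](c2c(OCc5ccccc5)cc(OCc5ccccc5)c4c2O[C@H](c2ccc(OCc5ccccc5)c(OCc5ccccc5)c2)[C@H](OC(=O)c2cc(OCc5ccccc5)c(OCc5ccccc5)c(OCc5ccccc5)c2)C4)[C@@H](OC(=O)c2cc(OCc5ccccc5)c(OCc5ccccc5)c(OCc5ccccc5)c2)[C@@H](c2ccc(OCc5ccccc5)c(OCc5ccccc5)c2)O3)c2c(OCc5ccccc5)cc(OCc5ccccc5)cc2O[C@@H]1c1ccc(OCc5ccccc5)c(OCc5ccccc5)c1)c1cc(OCc5ccccc5)c(OCc5ccccc5)c(OCc5ccccc5)c1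

A5 | alternative 2 | perbenzylated middle–lower dimer digallate, 6-carbaldehyde, 8-bromo | O=Cc2c(OCc5ccccc5)c(Br)c3c(c2OCc5ccccc5)[C@H](c2c(OCc5ccccc5)cc(OCc5ccccc5)c4c2O[C@H](c2ccc(OCc5ccccc5)c(OCc5ccccc5)c2)[C@H](OC(=O)c2cc(OCc5ccccc5)c(OCc5ccccc5)c(OCc5ccccc5)c2)C4)[C@@H](OC(=O)c2cc(OCc5ccccc5)c(OCc5ccccc5)c(OCc5ccccc5)c2)[C@@H](c2ccc(OCc5ccccc5)c(OCc5ccccc5)c2)O3

A6 | alternative 2 | 3,5-bis(benzyloxy)phenol | Oc1cc(OCc2ccccc2)cc(OCc2ccccc2)c1

A7 | alternative 2 | (Z)-2-[3,4-bis(benzyloxy)phenyl]ethenyl 3,4,5-tris(benzyloxy)benzoate | O=C(O/C=C\c1ccc(OCc2ccccc2)c(OCc2ccccc2)c1)c1cc(OCc2ccccc2)c(OCc2ccccc2)c(OCc2ccccc2)c1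

A8 | alternative 3 | perbenzylated trimer with free C3 hydroxyl on the middle unit, gallates on the upper and lower units | O=C(O[C@@H]1[C@@H](c2c(OCc5ccccc5)cc3c(c2OCc5ccccc5)[C@H](c2c(OCc5ccccc5)cc(OCc5ccccc5)c4c2O[C@H](c2ccc(OCc5ccccc5)c(OCc5ccccc5)c2)[C@H](OC(=O)c2cc(OCc5ccccc5)c(OCc5ccccc5)c(OCc5ccccc5)c2)C4)[C@@H](O)[C@@H](c2ccc(OCc5ccccc5)c(OCc5ccccc5)c2)O3)c2c(OCc5ccccc5)cc(OCc5ccccc5)cc2O[C@@H]1c1ccc(OCc5ccccc5)c(OCc5ccccc5)c1)c1cc(OCc5ccccc5)c(OCc5ccccc5)c(OCc5ccccc5)c1

A9 | alternative 3 | (Z)-1-[3,4-bis(benzyloxy)phenyl]-3-(lower unit-8-yl)-3-(hub aryl)propene with O1 as tert-butyldimethylsilyl ether, gallates on the upper and lower units | O=C(O[C@@H]1[C@@H](c2c(OCc5ccccc5)cc(O[Si](C)(C)C(C)(C)C)c(c2OCc5ccccc5)[C@H](c2c(OCc5ccccc5)cc(OCc5ccccc5)c4c2O[C@H](c2ccc(OCc5ccccc5)c(OCc5ccccc5)c2)[C@H](OC(=O)c2cc(OCc5ccccc5)c(OCc5ccccc5)c(OCc5ccccc5)c2)C4)/C=C\c2ccc(OCc5ccccc5)c(OCc5ccccc5)c2)c2c(OCc5ccccc5)cc(OCc5ccccc5)cc2O[C@@H]1c1ccc(OCc5ccccc5)c(OCc5ccccc5)c1)c1cc(OCc5ccccc5)c(OCc5ccccc5)c(OCc5ccccc5)c1
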